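The ten-membered carbocycle is closed at the bond joining the ring CH2 (β to the carbinol carbon) to the methyl-bearing oxirane carbon. Before epoxidation this carbon is the sp2 terminus of a Z-trisubstituted alkene, and the ring is a nearly strain-free cis,cis-cyclodeca-1,6-diene; an intramolecular B-alkyl Suzuki–Miyaura coupling of a vinyl carbinol with a (Z)-iodoalkene therefore closes it from an open trans-γ-butyrolactone carrying both arms (α-methylene masked as its Me2NH adduct). The chair of this diene then directs an anti bromohydrin/closure sequence to the oxirane. The lactone triad comes from an indium Barbier reaction of a chiral 3-(bromomethyl)butenolide; two catalytic propiolate additions set the remaining centres.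

Key step: step 14

Remarks on the chemistry:
- The facial sense of the Zn–ProPhenol alkynylation is assigned by analogy with its reported propiolate additions; both ligand antipodes are commercial, so the antipodes in steps 1 and 6 are exchanged if the sense is the opposite.
- Organometallics formed and consumed within a single operation (zinc acetylides, the vinylcuprate, the allylindium) are not numbered; species that persist between two stages of a one-pot step are.
- The lactone α-carbon of 20–23 is a temporary stereocentre of no consequence and is drawn unspecified.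

Step 1
Reactants: 1 methyl propiolate; 2 acrolein
Product: 3 methyl (4R)-4-hydroxyhex-5-en-2-ynoate
Conditions: (S,S)-ProPhenol (10 mol %), Me2Zn, Ph3P=O (20 mol %), toluene, 0 °C; aq. NH4Cl
Reagents that add atoms: none
Why: Zn–ProPhenol-catalysed enantioselective alkynylation of an enal (Trost) should deliver the zinc acetylide of 1 to one aldehyde face, so that the catalyst alone sets the carbinol carbon as R.

Step 2
Reactants: 3 methyl (4R)-4-hydroxyhex-5-en-2-ynoate
Product: 4 methyl (4R)-4-[(tert-butyldimethylsilyl)oxy]hex-5-en-2-ynoate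
Conditions: TBSCl, imidazole, DMF, 0 °C → rt
Reagents that add atoms: tert-butyldimethylsilyl chloride, CC(C)(C)[Si](C)(C)Cl
Why: Standard silylation of a secondary alcohol; the ether prevents lactonisation in step 3 and later keeps this oxygen out of the bromonium chemistry.

Step 3
Reactants: 4 methyl (4R)-4-[(tert-butyldimethylsilyl)oxy]hex-5-en-2-ynoate
Product: 5 methyl (2Z,4R)-4-[(tert-butyldimethylsilyl)oxy]-3-methylhexa-2,5-dienoate
Conditions: Me2CuLi (from MeLi, CuI), THF, −78 °C; MeOH then aq. NH4Cl at −78 °C
Reagents that add atoms: lithium dimethylcuprate, [Li+].C[Cu-]C (made from methyllithium, [Li]C, and copper(I) iodide)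
Why: syn-Carbocupration (cuprate conjugate addition) of the ynoate with protonation at −78 °C should place CH3 and H cis, so the ester and the silyloxy-bearing carbon end up cis (2Z), with the stereocentre untouched.

Step 4
Reactants: 5 methyl (2Z,4R)-4-[(tert-butyldimethylsilyl)oxy]-3-methylhexa-2,5-dienoate
Product: 6 (2Z,4R)-4-[(tert-butyldimethylsilyl)oxy]-3-methylhexa-2,5-dien-1-ol
Conditions: DIBAL-H, CH2Cl2, −78 °C; Rochelle salt
Reagents that add atoms: none
Why: 1,2-Reduction of the enoate by DIBAL-H at low temperature should give the allylic alcohol without affecting the silyl ether or the alkene geometry.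

Step 5
Reactants: 6 (2Z,4R)-4-[(tert-butyldimethylsilyl)oxy]-3-methylhexa-2,5-dien-1-ol
Product: 7 (2Z,4R)-4-[(tert-butyldimethylsilyl)oxy]-3-methylhexa-2,5-dienal
Conditions: activated MnO2, CH2Cl2, rt, dark; used at once
Reagents that add atoms: none
Why: Neutral MnO2 oxidation of the allylic alcohol should give the Z enal with retention of geometry.

Step 6
Reactants: 7 (2Z,4R)-4-[(tert-butyldimethylsilyl)oxy]-3-methylhexa-2,5-dienal; 1 methyl propiolate
Product: 8 methyl (4S,5Z,7R)-7-[(tert-butyldimethylsilyl)oxy]-4-hydroxy-6-methylnona-5,8-dien-2-ynoate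
Conditions: (R,R)-ProPhenol (20 mol %), Me2Zn, Ph3P=O (40 mol %), toluene, 4 °C; aq. NH4Cl
Reagents that add atoms: none
Why: Second Zn–ProPhenol alkynylation with the antipodal ligand, in which catalyst control (the existing stereocentre is remote) should set the new carbinol carbon as S.

Step 7
Reactants: 8 methyl (4S,5Z,7R)-7-[(tert-butyldimethylsilyl)oxy]-4-hydroxy-6-methylnona-5,8-dien-2-ynoate
Product: 10 (5S)-3-(hydroxymethyl)-5-[(1Z,3R)-3-[(tert-butyldimethylsilyl)oxy]-2-methylpenta-1,4-dien-1-yl]furan-2(5H)-one, via vinylalane 9 (not isolated)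
Conditions: i-Bu2AlH (2.3 equiv), THF/HMPA, 0 °C; then HCHO (gas, from paraformaldehyde), 0 °C → rt; Rochelle salt
Reagents that add atoms: formaldehyde, C=O; diisobutylaluminium hydride, CC(C)C[AlH]CC(C)C (its atoms are in 9 only)
Why: Conjugate syn-hydroalumination of the ynoate (Tsuda–Saegusa vinylalumination) should give the α-alumino enoate 9, whose C–Al bond is hydroxymethylated with retention, and the γ-alkoxide, now cis to the ester, lactonises to the butenolide without touching the carbinol stereocentre.

Step 8
Reactants: 10 (5S)-3-(hydroxymethyl)-5-[(1Z,3R)-3-[(tert-butyldimethylsilyl)oxy]-2-methylpenta-1,4-dien-1-yl]furan-2(5H)-one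
Product: 11 (5S)-3-(bromomethyl)-5-[(1Z,3R)-3-[(tert-butyldimethylsilyl)oxy]-2-methylpenta-1,4-dien-1-yl]furan-2(5H)-one
Conditions: CBr4, PPh3, CH2Cl2, 0 °C
Reagents that add atoms: carbon tetrabromide, BrC(Br)(Br)Br
Why: Appel bromination of the primary allylic alcohol under neutral conditions, so the base-sensitive C5–H of the butenolide is not enolised.

Step 9
Reactants: 12 but-2-yn-1-ol
Product: 14 (2Z)-3-iodobut-2-en-1-ol, via alkenylalanate 13 (not isolated)
Conditions: Red-Al, THF, 0 °C → rt; then I2, THF, −78 → 0 °C
Reagents that add atoms: iodine, II; Red-Al, [Na+].COCCO[AlH2-]OCCOC (its atoms are in 13 only)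
Why: Hydroxyl-directed trans-hydroalumination places aluminium on the distal alkyne carbon in the five-membered alanate 13, and iodinolysis with retention should give the iodide cis to the CH2OH group.

Step 10
Reactants: 14 (2Z)-3-iodobut-2-en-1-ol
Product: 15 (2Z)-3-iodobut-2-enal
Conditions: activated MnO2, CH2Cl2, rt, dark; used at once
Reagents that add atoms: none
Why: Neutral allylic oxidation with MnO2 should retain the Z geometry of the iodoalkene.

Step 11
Reactants: 11 (5S)-3-(bromomethyl)-5-[(1Z,3R)-3-[(tert-butyldimethylsilyl)oxy]-2-methylpenta-1,4-dien-1-yl]furan-2(5H)-one; 15 (2Z)-3-iodobut-2-enal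
Product: 16 (4S,5S)-4-[(1S,2Z)-1-hydroxy-3-iodobut-2-en-1-yl]-3-methylidene-5-[(1Z,3R)-3-[(tert-butyldimethylsilyl)oxy]-2-methylpenta-1,4-dien-1-yl]oxolan-2-one
Conditions: In powder, THF/H2O (1:1), rt
Reagents that add atoms: none
Why: Indium-mediated Barbier allylation with γ-attack of the 2-carbonyl allylindium (known for 3-(bromomethyl)furan-2(5H)-one) should form the new bond at C4 anti to the C5 substituent (trans lactone), while the ring-locked E-type allyl geometry in a closed chair transition state with the aldehyde substituent equatorial sets the carbinol carbon as 1S.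

Step 12
Reactants: 16 (4S,5S)-4-[(1S,2Z)-1-hydroxy-3-iodobut-2-en-1-yl]-3-methylidene-5-[(1Z,3R)-3-[(tert-butyldimethylsilyl)oxy]-2-methylpenta-1,4-dien-1-yl]oxolan-2-one; 17 angelic acid
Product: 19 (1S,2Z)-3-iodo-1-{(2S,3R)-4-methylidene-5-oxo-2-[(1Z,3R)-3-[(tert-butyldimethylsilyl)oxy]-2-methylpenta-1,4-dien-1-yl]oxolan-3-yl}but-2-en-1-yl (2Z)-2-methylbut-2-enoate, via mixed anhydride 18 (not isolated)
Conditions: 2,4,6-Cl3C6H2COCl, Et3N, toluene, rt; then 16, toluene, 75 °C (no DMAP)
Reagents that add atoms: 2,4,6-trichlorobenzoyl chloride, O=C(Cl)c1c(Cl)cc(Cl)cc1Cl (its atoms are in 18 only)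
Why: Yamaguchi mixed-anhydride acylation esterifies the secondary alcohol with retention at carbon, and the DMAP-free protocol is the usual way to keep the angelate Z.

Step 13
Reactants: 19 the angelate described in step 12
Product: 20 dimethylamine adduct of 19, i.e. 19 with the 4-methylidene group replaced by a 4-[(dimethylamino)methyl] group
Conditions: Me2NH (2 M in THF), THF, 0 °C → rt
Reagents that add atoms: dimethylamine, CNC
Why: Aza-Michael addition masks the α-methylene lactone (a known protecting tactic) against hydroboration, Heck cyclisation and hydroxide addition in step 14.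

Step 14
Reactants: 20 dimethylamine adduct of 19
Product: 22 macrocyclic amine, the ten-membered cis,cis-cyclodeca-1,6-diene trans-fused to the 3-[(dimethylamino)methyl]-γ-lactone with the OTBS and angelate groups in place, via B-alkyl-9-BBN 21 (not isolated)
Conditions: 9-BBN, THF, 0 °C → rt; then slow addition (syringe pump) to Pd(dppf)Cl2 (20 mol %), AsPh3, Cs2CO3, DMF/THF/H2O, rt, ca. 2 mM
Reagents that add atoms: 9-borabicyclo[3.3.1]nonane, B1C2CCCC1CCC2 (its atoms are in 21 only)
Why: Anti-Markovnikov hydroboration of the only monosubstituted alkene gives the primary borane 21; oxidative addition of Pd(0) into the (Z)-C(sp2)–I bond, base-assisted B→Pd transfer of the primary alkyl group and reductive elimination then form the CH2–C(CH3)= bond with retention of the Z geometry. The closest known reaction type is the B-alkyl Suzuki–Miyaura macrocyclisation. The one ring closed is the ten-membered carbocycle, by C(sp3)–C(sp2) reductive elimination from an eleven-membered palladacycle; no stereocentre is created, and the four existing ones and both Z alkenes are carried through unchanged. The closure exploits the fact that the ring at this oxidation level is a cis,cis-cyclodeca-1,6-diene, whose chair is nearly strain-free and lets all three oxygen substituents sit outside, while the two Z alkenes and the trans-lactone turn bring the chain ends together. The step needs hydroboration of the vinyl group over the trisubstituted, iodo-substituted and conjugated alkenes (secured by 9-BBN and by the masked lactone, which also removes the 5-exo Heck pathway) and ring closure over oligomerisation and β-hydride elimination (slow addition at high dilution, dppf/AsPh3).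

Step 15
Reactants: 22 macrocyclic amine
Product: 24 macrocyclic diene, the ten-membered ring of the target with a (Z)-C(CH3)=CH alkene in place of the oxirane and a TBS ether on the carbinol, via ammonium iodide 23 (not isolated)
Conditions: MeI, MeCN, rt; evaporate; then aq. NaHCO3/EtOAc, rt
Reagents that add atoms: iodomethane, CI (its atoms are in 23 only)
Why: Exhaustive N-methylation followed by hydrogencarbonate-induced E1cB (Hofmann-type) elimination of trimethylamine should regenerate the α-methylene lactone under conditions that leave the esters untouched.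

Step 16
Reactants: 24 macrocyclic diene
Product: 26 TBS ether of the target, via bromohydrin 25 (not isolated)
Conditions: NBS, THF/H2O (4:1), 0 °C; then DBU, CH2Cl2, 0 °C → rt
Reagents that add atoms: water, O; N-bromosuccinimide, O=C1CCC(=O)N1Br (its bromine is in 25 only)
Why: Bromohydrin formation and base closure: in the chair of the cyclodeca-1,6-diene the two allylic ring bonds flanking the C(CH3)=CH alkene lie on opposite faces, so Br+ should add to the CH carbon anti to the CH(OAng)–CH(lactone) bond and water to the methyl-bearing carbon anti to the CH2–CH2 bond (anti, Markovnikov), and SN2 closure by the tertiary alkoxide with inversion at CHBr then gives the cis-oxirane with both new centres on the face that direct oxygen transfer would not favour, the other ring alkene being deactivated by two allylic oxygens.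

Step 17
Reactants: 26 TBS ether of the target
Product: 27 CNP0191628.1
Conditions: HF·pyridine, pyridine, THF, 0 °C → rt
Reagents that add atoms: none
Why: Buffered fluoride cleavage of the allylic silyl ether should leave the oxirane, the angelate and the α-methylene lactone intact.

Compound list
1 | methyl propiolate | C#CC(=O)OC | starting material
2 | acrolein | C=CC=O | starting material
3 | methyl (4R)-4-hydroxyhex-5-en-2-ynoate | COC(=O)C#C[C@H](O)C=C | intermediate
4 | methyl (4R)-4-[(tert-butyldimethylsilyl)oxy]hex-5-en-2-ynoate | COC(=O)C#C[C@H](O[Si](C)(C)C(C)(C)C)C=C | intermediate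
5 | methyl (2Z,4R)-4-[(tert-butyldimethylsilyl)oxy]-3-methylhexa-2,5-dienoate | COC(=O)/C=C(/C)[C@H](O[Si](C)(C)C(C)(C)C)C=C | intermediate
6 | (2Z,4R)-4-[(tert-butyldimethylsilyl)oxy]-3-methylhexa-2,5-dien-1-ol | OC/C=C(/C)[C@H](O[Si](C)(C)C(C)(C)C)C=C | intermediate
7 | (2Z,4R)-4-[(tert-butyldimethylsilyl)oxy]-3-methylhexa-2,5-dienal | O=C/C=C(/C)[C@H](O[Si](C)(C)C(C)(C)C)C=C | intermediate
8 | methyl (4S,5Z,7R)-7-[(tert-butyldimethylsilyl)oxy]-4-hydroxy-6-methylnona-5,8-dien-2-ynoate | COC(=O)C#C[C@@H](O)/C=C(/C)[C@H](O[Si](C)(C)C(C)(C)C)C=C | intermediate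
9 | vinylalane: 8 after O-alumination and syn-hydroalumination (Al on C2 cis to H-3, ester cis to C4) | COC(=O)/C([Al](CC(C)C)CC(C)C)=C\[C@@H](O[Al](CC(C)C)CC(C)C)/C=C(/C)[C@H](O[Si](C)(C)C(C)(C)C)C=C | intermediate
10 | (5S)-3-(hydroxymethyl)-5-[(1Z,3R)-3-[(tert-butyldimethylsilyl)oxy]-2-methylpenta-1,4-dien-1-yl]furan-2(5H)-one | OCC1=C[C@H](/C=C(/C)[C@H](O[Si](C)(C)C(C)(C)C)C=C)OC1=O | intermediate
11 | (5S)-3-(bromomethyl)-5-[(1Z,3R)-3-[(tert-butyldimethylsilyl)oxy]-2-methylpenta-1,4-dien-1-yl]furan-2(5H)-one | BrCC1=C[C@H](/C=C(/C)[C@H](O[Si](C)(C)C(C)(C)C)C=C)OC1=O | intermediate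
12 | but-2-yn-1-ol | CC#CCO | starting material
13 | sodium 2,2-bis(2-methoxyethoxy)-3-methyl-2,5-dihydro-1,2-oxaluminol-2-uide (cyclic alkenylalanate) | CC1=CCO[Al-]1(OCCOC)OCCOC.[Na+] | intermediate
14 | (2Z)-3-iodobut-2-en-1-ol | OC/C=C(/C)I | intermediate
15 | (2Z)-3-iodobut-2-enal | O=C/C=C(/C)I | intermediate
16 | (4S,5S)-4-[(1S,2Z)-1-hydroxy-3-iodobut-2-en-1-yl]-3-methylidene-5-[(1Z,3R)-3-[(tert-butyldimethylsilyl)oxy]-2-methylpenta-1,4-dien-1-yl]oxolan-2-one | C=C1C(=O)O[C@@H](/C=C(/C)[C@H](O[Si](C)(C)C(C)(C)C)C=C)[C@@H]1[C@H](O)/C=C(/C)I | intermediate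
17 | angelic acid, (2Z)-2-methylbut-2-enoic acid | C/C=C(/C)C(=O)O | starting material
18 | angelic 2,4,6-trichlorobenzoic anhydride | C/C=C(/C)C(=O)OC(=O)c1c(Cl)cc(Cl)cc1Cl | intermediate
19 | (1S,2Z)-3-iodo-1-{(2S,3R)-4-methylidene-5-oxo-2-[(1Z,3R)-3-[(tert-butyldimethylsilyl)oxy]-2-methylpenta-1,4-dien-1-yl]oxolan-3-yl}but-2-en-1-yl (2Z)-2-methylbut-2-enoate | C=C1C(=O)O[C@@H](/C=C(/C)[C@H](O[Si](C)(C)C(C)(C)C)C=C)[C@@H]1[C@H](OC(=O)/C(C)=C\C)/C=C(/C)I | intermediate
20 | dimethylamine adduct of 19 (4-[(dimethylamino)methyl] lactone, α-carbon unspecified) | CN(C)CC1C(=O)O[C@@H](/C=C(/C)[C@H](O[Si](C)(C)C(C)(C)C)C=C)[C@@H]1[C@H](OC(=O)/C(C)=C\C)/C=C(/C)I | intermediate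
21 | B-alkyl-9-BBN from 20 (terminal vinyl converted to CH2CH2–B) | CN(C)CC1C(=O)O[C@@H](/C=C(/C)[C@H](O[Si](C)(C)C(C)(C)C)CCB2C3CCCC2CCC3)[C@@H]1[C@H](OC(=O)/C(C)=C\C)/C=C(/C)I | intermediate
22 | macrocyclic amine: cis,cis-cyclodeca-1,6-diene trans-fused to the 3-[(dimethylamino)methyl]-γ-lactone, with OTBS and angelate | CN(C)CC1C(=O)O[C@H]2/C=C(/C)[C@H](O[Si](C)(C)C(C)(C)C)CC/C(C)=C\[C@@H](OC(=O)/C(C)=C\C)[C@H]12 | intermediate
23 | trimethylammonium iodide of 22 | C[N+](C)(C)CC1C(=O)O[C@H]2/C=C(/C)[C@H](O[Si](C)(C)C(C)(C)C)CC/C(C)=C\[C@@H](OC(=O)/C(C)=C\C)[C@H]12.[I-] | intermediate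
24 | macrocyclic diene: target ring with (Z)-C(CH3)=CH in place of the oxirane, α-methylene lactone, OTBS | C=C1C(=O)O[C@H]2/C=C(/C)[C@H](O[Si](C)(C)C(C)(C)C)CC/C(C)=C\[C@@H](OC(=O)/C(C)=C\C)[C@H]12 | intermediate
25 | bromohydrin of 24 (tertiary OH on the methyl-bearing carbon, Br on the adjacent CH, anti) | C=C1C(=O)O[C@H]2/C=C(/C)[C@H](O[Si](C)(C)C(C)(C)C)CC[C@@](C)(O)[C@H](Br)[C@@H](OC(=O)/C(C)=C\C)[C@H]12 | intermediate
26 | O-TBS ether of the target | C=C1C(=O)O[C@H]2/C=C(/C)[C@H](O[Si](C)(C)C(C)(C)C)CC[C@@]3(C)O[C@H]3[C@@H](OC(=O)/C(C)=C\C)[C@H]12 | intermediate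
27 | CNP0191628.1 | C=C1C(=O)O[C@H]2/C=C(/C)[C@H](O)CC[C@@]3(C)O[C@H]3[C@@H](OC(=O)/C(C)=C\C)[C@H]12 | target

Total step count: 17. Longest linear sequence: 15 (steps 1–8 and 11–17).

Steps most likely to fail

Step 14. Oligomerisation, protodeboronation or β-hydride elimination may outrun the intramolecular transmetallation, and Pd(0) may ionise the allylic esters once the iodide is consumed. The fallback forms the same bond by an intramolecular Negishi coupling and sets out from 20. Hydroboration with 9-BBN followed by NaBO3 oxidation would give the primary alcohol F1. I2/PPh3/imidazole would convert it into the primary iodide F2, used at once. Zinc insertion (Zn dust, LiCl, DMA) would give the alkylzinc iodide F3, and Pd2(dba)3/SPhos under high dilution would close the ring and return to the route at 22.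

Step 16. The bromonium ion may form at the other trisubstituted ring alkene or on the other face, or an ester carbonyl may take part in opening it. The fallback is a reagent-controlled Shi epoxidation (fructose-derived ketone of the antipode that delivers oxygen to the required face, Oxone, K2CO3, MeCN/DMM/H2O, 0 °C). It sets out from 24 and returns directly at 26; it makes no new compound (F0).

Step 11. Facial discrimination at the aldehyde may be poor if open and closed transition states compete, and some α-attack of the allylindium may occur. The fallback sets out from 11. Base-free Pd-catalysed borylation with B2pin2 would give the allylboronate F4. Its allylboration of 15 under chiral phosphoric acid catalysis (TRIP antipode chosen for the required aldehyde face, closed six-membered transition state) would give the O-boryl adduct F5, which is hydrolysed on work-up and returns to the route at 16.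

Further compounds
F1 | step 14 | primary alcohol from hydroboration–oxidation of 20 | CN(C)CC1C(=O)O[C@@H](/C=C(/C)[C@H](O[Si](C)(C)C(C)(C)C)CCO)[C@@H]1[C@H](OC(=O)/C(C)=C\C)/C=C(/C)I
F2 | step 14 | primary iodide from F1 | CN(C)CC1C(=O)O[C@@H](/C=C(/C)[C@H](O[Si](C)(C)C(C)(C)C)CCI)[C@@H]1[C@H](OC(=O)/C(C)=C\C)/C=C(/C)I
F3 | step 14 | alkylzinc iodide from F2 | CN(C)CC1C(=O)O[C@@H](/C=C(/C)[C@H](O[Si](C)(C)C(C)(C)C)CC[Zn]I)[C@@H]1[C@H](OC(=O)/C(C)=C\C)/C=C(/C)I
F0 | step 16 | none | none
F4 | step 11 | (5S)-3-[(4,4,5,5-tetramethyl-1,3,2-dioxaborolan-2-yl)methyl]-5-[(1Z,3R)-3-[(tert-butyldimethylsilyl)oxy]-2-methylpenta-1,4-dien-1-yl]furan-2(5H)-one | CC1(C)OB(CC2=C[C@H](/C=C(/C)[C@H](O[Si](C)(C)C(C)(C)C)C=C)OC2=O)OC1(C)C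
F5 | step 11 | O-pinacolboryl ether of 16 | C=C1C(=O)O[C@@H](/C=C(/C)[C@H](O[Si](C)(C)C(C)(C)C)C=C)[C@@H]1[C@H](OB2OC(C)(C)C(C)(C)O2)/C=C(/C)I
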